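**Late readings.** Late in the zeta run the flask slows below any steady first-order decay: the first-order constant read from the readings is 0.0206 min⁻¹ at 12.0 min but 0.0157 min⁻¹ at 80.0 min. So I try the odds instead, target divided by starting material left. In zeta they read 0.280 at the first reading and 2.51 at the last, a slope of 0.0328 min⁻¹, and the readings between lie near that line. Straight odds mean a rate that goes with the square of the starting material left, as long as the reagent stays steady.

| setting | zeta | spring | dawn | midnight | summer | noon |
|---|---|---|---|---|---|---|
| starting material | 0.63 M | 0.50 M | 0.80 M | 1.2 M | 1.5 M | 2.5 M |
| gas | 200 mM (held) | 200 mM (held) | 200 mM (held) | 200 mM (held) | 200 mM (held) | 200 mM (held) |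
| remark | run made earlier |  |  |  |  |  |
| time |  | 80 min | 80 min | 80 min | 80 min | 80 min |

zeta run (percent of the starting material charged): time / min: target / % = 12.0: 21.9; 25.0: 40.1; 30.0: 45.1; 50.0: 61.2; 60.0: 62.1; 80.0: 71.5

(standard deviation of a reading: 1 percentage point)

- at the start none of reagent is dissolved
- the numbers in the tables scatter by 1 percentage point (one standard deviation)
- what may be going on: starting material + reagent -> target; gas <-> reagent
- "hardly changes" means that all values lie within two and a half points (for a concentration: within two and a half percent of the largest)

- amount of target at the end, in percent of the starting material charged for spring, dawn, midnight, summer, noon, in this order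
- how the row runs (falls all the way / rises, then falls / hardly changes / rises all the way / falls, then rises)

**The rule.** Dividing the slope by the zeta charge gives my odds constant, an apparent second-order constant, of 0.0520 L mol⁻¹ min⁻¹. The odds at any time are this constant times the charge times the time since the line began. I take the constant to hold at every charge, with the reagent as steady as in zeta.

**The ladder.** The line starts at 3.44 min, which I read as the time the reagent takes to fill. By my rule, next comes the time at which target equals starting material left: 11.1 min in noon and 41.9 min in spring. The asked 80 min is longer than both, so by my rule spring and noon stand past that point by then. My row is 66.6 %, 76.1 %, 82.7 %, 85.7 % and 90.9 %, rising with the charge. Noon is my shakiest point: its charge of 2.5 M stands above those of the other flasks, zeta's 0.63 M among them.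

**The forecast.** The forecast differs: 73 %, 68 %, 62 %, 57 % and 43 %, a row that falls all the way, on the ground that “Higher charges should therefore drain the reagent”.

**The result.** The flasks give 66.2 %, 75.0 %, 80.9 %, 83.5 % and 87.6 %, a row that rises all the way.

    starting material + reagent → target, rate k1*[starting material]^2*[reagent] (k = 0.00440 L² mol⁻² s⁻¹)
    gas ⇌ reagent, rate k2*(csat - [reagent]) (kL = 0.00750 s⁻¹)

**Noon, then spring.** At 40.0 min noon holds 0.149 M of reagent, less than the 200 mM of saturation, and it ends at 87.6 % against my 90.9 %. Carried to 800 min in spring, the odds constant of 0.0520 L mol⁻¹ min⁻¹ gives 95.4 % target, and the flask holds 95.4 %.

Readings and results are simulated with made-up constants; scatter was added.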